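**Retrosynthetic overview**

1. Target 17 ⇐ acyclic (Z)-enal 13, a 4''-acyloxy-3''-oxo-geranylhydroquinone carried as its dimethyl ether. One flask with CAN: quinone → o-quinone methide → furan → quinone, copying 3''-oxo-geranylhydroquinone → shikonofuran → echinofuran-type quinone.
2. 13 ⇐ diol 10 (oxidise the primary allylic alcohol only, then esterify the one remaining OH) ⇐ ester 9 (DIBAL-H).
3. 9 ⇐ (Z)-β-iodoacrylate 6 + 2,5-dimethoxybenzylzinc (Negishi); this fixes the future CHO cis to the benzylic carbon.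
4. 6 ⇐ aldehyde 2 + ethyl propiolate + TMSI: one catalytic asymmetric iodo-aldol sets the only stereocentre and the alkene geometry.
5. Ring order: the six-membered ring is present from the start as a 1,4-dimethoxyarene; the furan is the only ring formed, in the last step, and the quinone is unveiled in the same flask.

Assumption: the (S)-prolinol-derived oxazaborolidinium directs attack to the si face of aldehyde 2, as in its other aldehyde additions, giving (R)-6; if Mosher analysis of 6 shows the opposite sense, the enantiomeric catalyst is used with no other change.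

**Route**

Step 1
Reactants: 1 4-methylpent-3-en-1-ol
Product: 2 4-methylpent-3-enal
Conditions: Dess–Martin periodinane (1.2 equiv), CH2Cl2, 0 °C to rt; short silica pad, used at once as a CH2Cl2 solution
Reagents that add atoms: none
Why: Dess–Martin oxidation is neutral and base-free, so the volatile β,γ-unsaturated aldehyde forms without the double bond moving into conjugation.

Step 2
Reactants: 2 4-methylpent-3-enal; 3 ethyl propiolate
Product: 6 ethyl (2Z)-2-[(1R)-1-hydroxy-4-methylpent-3-en-1-yl]-3-iodoprop-2-enoate, via silyl allenolate 4 (not isolated), via O-TMS aldol ether 5 (not isolated)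
Conditions: TMSI (1.2 equiv), (S)-oxazaborolidinium triflimide [from (S)-diphenylprolinol, o-tolylboroxine, Tf2NH] (20 mol%), EtCN, −78 °C; then 1 M HCl, THF, 0 °C
Reagents that add atoms: iodotrimethylsilane, C[Si](C)(C)I
Why: Iodide conjugate addition to the propiolate gives the β-iodo allenolate, which adds Mukaiyama-aldol fashion (asymmetric β-iodo Morita–Baylis–Hillman three-component coupling) to the aldehyde bound to the chiral Lewis acid; si-face attack sets the (R)-carbinol and the kinetically controlled low-temperature addition gives the (Z)-iodoalkene.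

Step 3
Reactants: 6 ethyl (2Z)-2-[(1R)-1-hydroxy-4-methylpent-3-en-1-yl]-3-iodoprop-2-enoate; 7 2-(chloromethyl)-1,4-dimethoxybenzene
Product: 9 ethyl (2Z)-4-(2,5-dimethoxyphenyl)-2-[(1R)-1-hydroxy-4-methylpent-3-en-1-yl]but-2-enoate, via (2,5-dimethoxybenzyl)zinc chloride 8 (not isolated)
Conditions: 7, Zn dust, LiCl, THF, 25 °C; then 6 (8 in 2.5-fold excess), Pd(OAc)2 (2 mol%), SPhos (4 mol%), THF, 25 °C
Reagents that add atoms: none
Why: LiCl-mediated zinc insertion gives the benzylic zinc reagent, and the Negishi sp2–sp3 coupling replaces iodide with retention of alkene geometry while tolerating the free hydroxyl and the ester.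

Step 4
Reactants: 9 ethyl (2Z)-4-(2,5-dimethoxyphenyl)-2-[(1R)-1-hydroxy-4-methylpent-3-en-1-yl]but-2-enoate
Product: 10 (2E,3R)-2-[2-(2,5-dimethoxyphenyl)ethylidene]-6-methylhept-5-ene-1,3-diol
Conditions: DIBAL-H (3.5 equiv), CH2Cl2, −78 to 0 °C; Rochelle salt work-up
Reagents that add atoms: none
Why: DIBAL-H reduces the conjugated ester 1,2 to the allylic alcohol without touching the alkenes, aryl ethers or stereocentre (the descriptor changes to E only because of CIP priorities; CH2OH stays cis to the arylmethyl group).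

Step 5
Reactants: 10 (2E,3R)-2-[2-(2,5-dimethoxyphenyl)ethylidene]-6-methylhept-5-ene-1,3-diol
Product: 11 (2Z)-4-(2,5-dimethoxyphenyl)-2-[(1R)-1-hydroxy-4-methylpent-3-en-1-yl]but-2-enal
Conditions: TEMPO (10 mol%), PhI(OAc)2 (1.1 equiv), CH2Cl2, 0 °C to rt
Reagents that add atoms: none
Why: The oxoammonium (TEMPO/PhI(OAc)2) oxidation is selective for the primary allylic alcohol over the hindered secondary one and is mild enough to keep the (Z)-enal geometry.

Step 6
Reactants: 11 (2Z)-4-(2,5-dimethoxyphenyl)-2-[(1R)-1-hydroxy-4-methylpent-3-en-1-yl]but-2-enal; 12 3-methylbutanoic anhydride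
Product: 13 (2Z)-4-(2,5-dimethoxyphenyl)-2-[(1R)-4-methyl-1-(3-methylbutanoyloxy)pent-3-en-1-yl]but-2-enal
Conditions: 12 (1.5 equiv), pyridine (3 equiv), DMAP (5 mol%), CH2Cl2, −20 to 0 °C
Reagents that add atoms: none
Why: DMAP-catalysed acyl transfer esterifies the only hydroxyl with retention at the stereocentre, and the cold, weakly basic conditions avoid SN2′ attack or γ-deprotonation of this Morita–Baylis–Hillman-type enal.

Step 7
Reactants: 13 (2Z)-4-(2,5-dimethoxyphenyl)-2-[(1R)-4-methyl-1-(3-methylbutanoyloxy)pent-3-en-1-yl]but-2-enal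
Product: 17 (1R)-1-[5-(3,6-dioxocyclohexa-1,4-dien-1-yl)furan-3-yl]-4-methylpent-3-en-1-yl 3-methylbutanoate, via quinone enal 14 (not isolated), via o-quinone methide 15 (not isolated), via furyl hydroquinone 16 (not isolated)
Conditions: CAN (4.4 equiv), MeCN–H2O (3:1), 0 °C to 20 °C
Reagents that add atoms: water, O
Why: Proposed new method: CAN oxidative demethylation gives quinone 14, whose CH2 (activated by both the quinone and the enal) tautomerises in the acidic medium to o-quinone methide 15; the cis-disposed formyl oxygen (or its hydrate OH) closes 5-exo onto the methide carbon, loss of H+/H2O aromatises both rings to 16 (a redox-neutral isomerisation of 14), and the remaining Ce(IV) oxidises 16 to 17; the stereocentre is not involved, and the closest known reactions are CAN demethylation of 1,4-dimethoxyarenes, tautomerisation of allylquinones to o-quinone methides with intramolecular O-trapping, and acid-mediated cyclodehydration of (Z)-γ-oxygenated enals to furans.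

**Compound list**

1 | 4-methylpent-3-en-1-ol | CC(C)=CCCO | starting material
2 | 4-methylpent-3-enal | CC(C)=CCC=O | intermediate
3 | ethyl propiolate | C#CC(=O)OCC | starting material
4 | (1-ethoxy-3-iodopropa-1,2-dien-1-yl)oxy(trimethyl)silane (silyl allenolate) | CCOC(O[Si](C)(C)C)=C=CI | intermediate (not isolated)
5 | ethyl (2Z)-3-iodo-2-[(1R)-4-methyl-1-(trimethylsilyloxy)pent-3-en-1-yl]prop-2-enoate | CCOC(=O)/C(=C\I)[C@H](O[Si](C)(C)C)CC=C(C)C | intermediate (not isolated)
6 | ethyl (2Z)-2-[(1R)-1-hydroxy-4-methylpent-3-en-1-yl]-3-iodoprop-2-enoate | CCOC(=O)/C(=C\I)[C@H](O)CC=C(C)C | intermediate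
7 | 2-(chloromethyl)-1,4-dimethoxybenzene | COc1ccc(OC)c(CCl)c1 | starting material
8 | (2,5-dimethoxybenzyl)zinc chloride | COc1ccc(OC)c(C[Zn]Cl)c1 | intermediate (not isolated)
9 | ethyl (2Z)-4-(2,5-dimethoxyphenyl)-2-[(1R)-1-hydroxy-4-methylpent-3-en-1-yl]but-2-enoate | CCOC(=O)/C(=C\Cc1cc(OC)ccc1OC)[C@H](O)CC=C(C)C | intermediate
10 | (2E,3R)-2-[2-(2,5-dimethoxyphenyl)ethylidene]-6-methylhept-5-ene-1,3-diol | OC/C(=C\Cc1cc(OC)ccc1OC)[C@H](O)CC=C(C)C | intermediate
11 | (2Z)-4-(2,5-dimethoxyphenyl)-2-[(1R)-1-hydroxy-4-methylpent-3-en-1-yl]but-2-enal | O=C/C(=C\Cc1cc(OC)ccc1OC)[C@H](O)CC=C(C)C | intermediate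
12 | 3-methylbutanoic anhydride | CC(C)CC(=O)OC(=O)CC(C)C | starting material
13 | (2Z)-4-(2,5-dimethoxyphenyl)-2-[(1R)-4-methyl-1-(3-methylbutanoyloxy)pent-3-en-1-yl]but-2-enal | O=C/C(=C\Cc1cc(OC)ccc1OC)[C@H](OC(=O)CC(C)C)CC=C(C)C | intermediate
14 | (2Z)-4-(3,6-dioxocyclohexa-1,4-dien-1-yl)-2-[(1R)-4-methyl-1-(3-methylbutanoyloxy)pent-3-en-1-yl]but-2-enal | O=C/C(=C\CC1=CC(=O)C=CC1=O)[C@H](OC(=O)CC(C)C)CC=C(C)C | intermediate (not isolated)
15 | (2Z)-4-(3-hydroxy-6-oxocyclohexa-2,4-dien-1-ylidene)-2-[(1R)-4-methyl-1-(3-methylbutanoyloxy)pent-3-en-1-yl]but-2-enal | O=C1C=CC(O)=CC1=C/C=C(\C=O)[C@H](OC(=O)CC(C)C)CC=C(C)C | intermediate (not isolated)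
16 | (1R)-1-[5-(2,5-dihydroxyphenyl)furan-3-yl]-4-methylpent-3-en-1-yl 3-methylbutanoate | CC(C)=CC[C@@H](OC(=O)CC(C)C)c1coc(-c2cc(O)ccc2O)c1 | intermediate (not isolated)
17 | (1R)-1-[5-(3,6-dioxocyclohexa-1,4-dien-1-yl)furan-3-yl]-4-methylpent-3-en-1-yl 3-methylbutanoate | CC(C)=CC[C@@H](OC(=O)CC(C)C)c1coc(C2=CC(=O)C=CC2=O)c1 | target

**Step count and risks**

Total step count: 7. Longest linear sequence: 7 (1 → 17).

Steps most likely to fail:

Step 7 (one-flask quinone / quinone-methide / furan cascade). The risks are oxa-6π closure of 15 to a 2H-chromene, Z→E drift of the enal before cyclisation, and over-oxidation of the furan by Ce(IV). The fallback sets out from 13 and comes back at 17. Luche reduction (NaBH4, CeCl3, MeOH, −40 °C) gives the allylic alcohol (2E,3R)-2-[2-(2,5-dimethoxyphenyl)ethylidene]-1-hydroxy-6-methylhept-5-en-3-yl 3-methylbutanoate F1. DDQ (2.2 equiv, CH2Cl2, 0 °C to rt) then removes hydride from the aryl/allyl-activated CH2, the cis CH2OH traps the methoxy-stabilised cation, and a second dehydrogenation gives the aryl furan (1R)-1-[5-(2,5-dimethoxyphenyl)furan-3-yl]-4-methylpent-3-en-1-yl 3-methylbutanoate F2. Here the ring closes at the aryl ether stage, with no free ortho oxygen to form a chromene, and the quinone is unveiled last with CAN (2.5 equiv, MeCN–H2O, 0 °C) to give 17.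

Step 2 (asymmetric iodo-aldol with an enolisable, isomerisation-prone aldehyde). The risks are low ee or yield. The fallback sets out from 2 (with 3) and comes back at 6. MgI2 (CH2Cl2, 0 °C) gives the racemic adduct ethyl (2Z)-2-(1-hydroxy-4-methylpent-3-en-1-yl)-3-iodoprop-2-enoate F3. Dess–Martin oxidation gives the ketone ethyl (2Z)-2-(iodomethylidene)-6-methyl-3-oxohept-5-enoate F4. Reduction with (S)-Me-CBS and catecholborane at −78 °C, with the substituted vinyl group as the large substituent, gives (R)-6; the stereocentre is then set by reagent-controlled reduction instead of C–C bond formation.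

Step 6 (acylation of the sensitive (Z)-hydroxy enal 11). The risks are Z→E isomerisation, SN2′ attack or loss of the new acyloxy group by γ-deprotonation. The fallback sets out from 10 and comes back at 13, bypassing 11. Primary-selective silylation (TESCl, imidazole, CH2Cl2, −78 °C) gives (2E,3R)-2-[2-(2,5-dimethoxyphenyl)ethylidene]-6-methyl-1-(triethylsilyloxy)hept-5-en-3-ol F5. Acylation with 12 (DMAP, Et3N), now with no enal present, gives (2E,3R)-2-[2-(2,5-dimethoxyphenyl)ethylidene]-6-methyl-1-(triethylsilyloxy)hept-5-en-3-yl 3-methylbutanoate F6. IBX in DMSO at rt cleaves and oxidises the primary TES ether directly to the aldehyde 13 under neutral conditions.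

**Further compounds**

F1 | step 7 | (2E,3R)-2-[2-(2,5-dimethoxyphenyl)ethylidene]-1-hydroxy-6-methylhept-5-en-3-yl 3-methylbutanoate | OC/C(=C\Cc1cc(OC)ccc1OC)[C@H](OC(=O)CC(C)C)CC=C(C)C
F2 | step 7 | (1R)-1-[5-(2,5-dimethoxyphenyl)furan-3-yl]-4-methylpent-3-en-1-yl 3-methylbutanoate | CC(C)=CC[C@@H](OC(=O)CC(C)C)c1coc(-c2cc(OC)ccc2OC)c1
F3 | step 2 | ethyl (2Z)-2-(1-hydroxy-4-methylpent-3-en-1-yl)-3-iodoprop-2-enoate (racemic) | CCOC(=O)/C(=C\I)C(O)CC=C(C)C
F4 | step 2 | ethyl (2Z)-2-(iodomethylidene)-6-methyl-3-oxohept-5-enoate | CCOC(=O)/C(=C\I)C(=O)CC=C(C)C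
F5 | step 6 | (2E,3R)-2-[2-(2,5-dimethoxyphenyl)ethylidene]-6-methyl-1-(triethylsilyloxy)hept-5-en-3-ol | CC[Si](CC)(CC)OC/C(=C\Cc1cc(OC)ccc1OC)[C@H](O)CC=C(C)C
F6 | step 6 | (2E,3R)-2-[2-(2,5-dimethoxyphenyl)ethylidene]-6-methyl-1-(triethylsilyloxy)hept-5-en-3-yl 3-methylbutanoate | CC[Si](CC)(CC)OC/C(=C\Cc1cc(OC)ccc1OC)[C@H](OC(=O)CC(C)C)CC=C(C)C
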